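- Over-reaction is slow, but at the full reagent charge target still halves by that step in 1.3 d, less than the run of 2.0 d, so what counts is how much reagent each target sees after it is born.

    initiator → 2 initiating radical (k1 = 9.76 × 10⁻⁴ min⁻¹)
    substrate + initiating radical → chain carrier (k2 = 43800 M⁻¹ min⁻¹)
    reagent + chain carrier → target + initiating radical (k3 = 9450 M⁻¹ min⁻¹)
    2 chain carrier → ended chains (k4 = 2 × 10⁷ M⁻¹ s⁻¹)
    reagent + target → over-reaction product (k5 = 7.59 × 10⁻⁴ M⁻¹ min⁻¹)

| setting | east | south-east | west | north |
|---|---|---|---|---|
| substrate | 0.12 M (fed, over 1.60 d) | 0.12 M | 0.12 M | 0.12 M |
| reagent | 0.480 M | 0.480 M | 0.480 M (fed, over 1.60 d) | 0.480 M |
| initiator | 0.60 mM | 0.60 mM | 0.60 mM | 0.60 mM |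
| time | 2.0 d | 2.0 d | 2.0 d |  |
| remark | a stirred flask in which substrate is dosed at a steady rate over 1.60 d without added volume, worked up at 2.0 d | a closed flask charged with all of it at once and left for 2.0 d | all but reagent at the start; reagent goes in evenly over 1.60 d, the run ends at 2.0 d | one stirred flow tank at steady state, fed with the mixture as stated, mean residence time 2.0 d |

- a species is counted by the substrate in it: one ended chains counts as two
- a doubled species enters its step squared and goes two at a time
- the stated concentrations are those of everything mixed, before any reaction; amounts are the same in each set-up
- the feed brings no volume worth counting
- run time (east): 2.0 d

* the set-up with the highest share of target in all that became target or over-reaction product, at the outlet or at the end ("none" if the first two lie within 2 percentage points) (east / south-east / west / north / none)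
* share of target in all that became target or over-reaction product, at the outlet or at the end, east
* share of target in all that became target or over-reaction product, at the outlet or at the end, south-east
* share of target in all that became target or over-reaction product, at the outlet or at the end, west
* share of target in all that became target or over-reaction product, at the outlet or at the end, north

- I freeze reagent: each target costs one and each over-reaction one more, so after the feed its fraction of charge stays between one and 0.500, and target then decays pseudo-first-order, which makes the share of target about exp(−exposure).
- West makes target at a rate set by reagent present times carrier, and the initiator behind the carrier halves in 0.493 d, shorter than the feed of 1.60 d, so I take two limits: if target-making ended with the feed, half would be born by 1.13 d, and the reagent present from then on gives an exposure of the median target, the step's constant times reagent times time from that birth to the end, of 0.420; with the carrier frozen and target forming on after the feed, half would be born by 1.39 d, at an exposure of 0.315.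
- With no reagent spent, the first limit gives west a floor of 65.7%; the second limit, charging a fraction 0.250 of the reagent as spent throughout, gives my ceiling of 79.0%, and I can tighten it no further by hand.
- At reagent fraction 0.750, east, with median birth mid-feed, gives 62.4%; south-east, born by about the initiator half-life 0.493 d, gives 55.3%; north, with its spread of ages, gives 56.0%.
- West's floor stands above these, so I name west.
- The forecast, holding that “Feeding the reagent keeps its level low”, says west, with 71% there (67% to 75%), 62.7% for east, 60% for south-east and 58% for north.
- The simulation gives west at 72.6%, inside my bracket, with east 63.4%, south-east 59.6% and north 57.8%.
- In west, half of the target-making turnover is done by 1.15 d, and the 0.850 d after it is shorter than target's half-life of 1.6 d at the end; read back, west's share is an exposure of 0.320, a fraction 0.762 of my 0.420.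
- Exposure scales with the reagent charge, so for the neighbour of west with 0.19 M of reagent it falls to 0.166, and at that read fraction the share is 88.1%; the computed neighbour gives 87.7%, with 77% of its substrate left at the end.

Its constants are made up.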